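The central resorcinol ring is cut at C2–C3, C1–C6 and C3–C4 (C1 = C–OMe, C3 = C–OH, C4 = benzyl-bearing, C5 = phenethyl-bearing carbon). A thermal cyclobutenone/ynol ether benzannulation forges that ring in one operation and exploits its 1,3-dioxygenation flanked by two adjacent carbon arms. The cyclobutenone carbonyl becomes the free C3–OH, methoxyacetylene supplies C1–OMe and C2–H, and the C4 benzyl and C5 phenethyl groups arrive on a racemic 4-benzyl-3-phenethylcyclobutenone whose two outer phenols are masked as benzyl ethers. A keteniminium–alkyne [2+2] assembles that cyclobutenone; one hydrogenolysis finishes.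

Key step: step 5

Remark: the target has no stereocentre, stereoaxis or stereogenic double bond, so it is one achiral compound and needs no enantiocontrol; the only stereocentre on the route (C4 of cyclobutenone 11) is made racemic and is erased in step 5; compounds 1, 4, 5 and 12 are taken as purchasable.

Step 1
Reactants: 1 3-[4-(benzyloxy)phenyl]propanoic acid
Product: 3 3-[4-(benzyloxy)phenyl]-N,N-dimethylpropanamide, via acyl imidazole 2 (not isolated)
Conditions: CDI (1.1 equiv), THF, rt; then Me2NH (2 M in THF, 2 equiv), rt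
Reagents that add atoms: dimethylamine, CNC
Why: Carbonyldiimidazole activation gives acyl imidazole 2, which undergoes nucleophilic acyl substitution with the secondary amine (CDI amide coupling) without touching the aryl benzyl ether.

Step 2
Reactants: 4 2-(benzyloxy)benzyl bromide; 5 1-(trimethylsilyl)propyne
Product: 8 4-[2-(benzyloxy)phenyl]but-1-yne, via lithiated silylpropyne 6 (not isolated), via silylated butyne 7 (not isolated)
Conditions: 5 (1.3 equiv), n-BuLi, THF, –78 → –20 °C; add 4, –78 °C → rt; then MeOH, K2CO3, rt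
Reagents that add atoms: none
Why: The silyl-capped propargyl lithium 6 is alkylated by the reactive benzylic bromide at its propargylic carbon (SN2 propargylation, the silyl group disfavouring the allenic terminus), and methanolic carbonate then cleaves the C(sp)–Si bond of 7 in the same flask.

Step 3
Reactants: 3 3-[4-(benzyloxy)phenyl]-N,N-dimethylpropanamide; 8 4-[2-(benzyloxy)phenyl]but-1-yne
Product: 11 racemic 4-[4-(benzyloxy)benzyl]-3-{2-[2-(benzyloxy)phenyl]ethyl}cyclobut-2-en-1-one, via keteniminium triflate 9 (not isolated), via cyclobuteniminium triflate 10 (not isolated)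
Conditions: Tf2O (1.2 equiv), ClCH2CH2Cl, –20 °C; then 8 (1.5 equiv), 2,4,6-collidine (1.2 equiv, slow addition), reflux; then aq NaHCO3, rt
Reagents that add atoms: water, O
Why: Ghosez keteniminium–alkyne [2+2] cycloaddition: O-triflation and deprotonation of 3 give 9, whose electrophilic central carbon bonds to the terminal alkyne carbon while its benzyl-bearing carbon bonds to the internal one, so that hydrolysis of iminium 10 should give the 3-phenethyl-4-benzyl pattern, the C4 stereocentre arising racemic (no control needed, it is erased in step 5) and the arene positions within reach of the cation being meta to the ether oxygens and therefore poor Friedel–Crafts sites.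

Step 4
Reactants: 12 chloroacetaldehyde dimethyl acetal
Product: 15 methoxyacetylene (methoxyethyne), via chlorovinyl ether 13 (not isolated), via sodium methoxyacetylide 14 (not isolated)
Conditions: NaNH2 (3 equiv, from Na, cat. Fe(NO3)3), liq. NH3, –33 °C; evaporate NH3; cold satd aq NaCl, –70 °C → warm, distil into a –78 °C trap; use at once as a cold toluene solution, behind a shield
Reagents that add atoms: none
Why: Two successive amide-induced β-eliminations (loss of methanol, then of HCl) give the acetylide 14, which is protonated on aqueous quench, and the low-boiling ynol ether is swept out of the salt slurry as it forms.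

Step 5
Reactants: 11 racemic 4-[4-(benzyloxy)benzyl]-3-{2-[2-(benzyloxy)phenyl]ethyl}cyclobut-2-en-1-one; 15 methoxyacetylene
Product: 20 2-[4-(benzyloxy)benzyl]-3-{2-[2-(benzyloxy)phenyl]ethyl}-5-methoxyphenol, via vinylketene 16 (not isolated), via vinylcyclobutenone 17 (not isolated), via dienylketene 18 (not isolated), via cyclohexadienone 19 (not isolated)
Conditions: 15 (3 equiv), degassed toluene, sealed tube, 80 °C, then 110 °C; then KOH, MeOH, rt
Reagents that add atoms: none
Why: Danheiser benzannulation: conrotatory 4π opening of 11 (benzyl group turning outward) gives vinylketene 16, whose ketene C=C adds methoxyacetylene in a [2+2] (forming C2–C3 and C1–C6) to give 4-vinylcyclobutenone 17; a second, reversible 4π opening gives dienylketene 18, which closes to dienone 19 and tautomerises to phenol 20. The closest known reaction type is the thermal annulation of cyclobutenones with alkoxyalkynes that delivers resorcinol monoethers. The one new ring, the central benzene ring, is closed by thermal disrotatory 6π electrocyclisation of 18, joining the ketene carbon (later C3–OH) to the benzyl-bearing carbon C4. No stereocentre is created, and the C4 stereocentre of 11 becomes an aromatic carbon, so its racemic nature has no consequence. The selectivity needed is the orientation of the ketene–alkyne [2+2]: the ynol ether is polarised so that its unsubstituted carbon is nucleophilic and bonds to the electrophilic ketene carbonyl carbon, which puts OMe meta to the new OH and leaves benzyl ortho and phenethyl meta to that OH. All atoms of both partners end up in 20, and the basic methanol treatment only returns any phenol that was O-acylated by 16.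

Step 6
Reactants: 20 2-[4-(benzyloxy)benzyl]-3-{2-[2-(benzyloxy)phenyl]ethyl}-5-methoxyphenol
Product: 21 2-(4-hydroxybenzyl)-3-[2-(2-hydroxyphenyl)ethyl]-5-methoxyphenol (CNP0260198.0)
Conditions: H2 (1 atm), 10% Pd/C, EtOAc/MeOH, rt
Reagents that add atoms: none
Why: Catalytic hydrogenolysis cleaves both aryl benzyl ethers, while the diarylmethane and bibenzyl C–C bonds, the aryl methyl ether and the arene rings are inert under these mild conditions.

Compound list
1 | 3-[4-(benzyloxy)phenyl]propanoic acid | OC(=O)CCc1ccc(OCc2ccccc2)cc1 | starting material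
2 | 1-{3-[4-(benzyloxy)phenyl]propanoyl}imidazole (formed in situ) | O=C(CCc1ccc(OCc2ccccc2)cc1)n1ccnc1 | intermediate
3 | 3-[4-(benzyloxy)phenyl]-N,N-dimethylpropanamide | CN(C)C(=O)CCc1ccc(OCc2ccccc2)cc1 | intermediate
4 | 2-(benzyloxy)benzyl bromide | BrCc1ccccc1OCc1ccccc1 | starting material
5 | 1-(trimethylsilyl)propyne | CC#C[Si](C)(C)C | starting material
6 | 3-lithio-1-(trimethylsilyl)propyne (formed in situ) | [Li]CC#C[Si](C)(C)C | intermediate
7 | {4-[2-(benzyloxy)phenyl]but-1-yn-1-yl}trimethylsilane (formed in situ) | C[Si](C)(C)C#CCCc1ccccc1OCc1ccccc1 | intermediate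
8 | 4-[2-(benzyloxy)phenyl]but-1-yne | C#CCCc1ccccc1OCc1ccccc1 | intermediate
9 | N-{3-[4-(benzyloxy)phenyl]prop-1-en-1-ylidene}-N-methylmethanaminium triflate (formed in situ) | C[N+](C)=C=CCc1ccc(OCc2ccccc2)cc1.[O-]S(=O)(=O)C(F)(F)F | intermediate
10 | racemic N-{4-[4-(benzyloxy)benzyl]-3-{2-[2-(benzyloxy)phenyl]ethyl}cyclobut-2-en-1-ylidene}-N-methylmethanaminium triflate (formed in situ) | C[N+](C)=C1C=C(CCc2ccccc2OCc2ccccc2)C1Cc1ccc(OCc2ccccc2)cc1.[O-]S(=O)(=O)C(F)(F)F | intermediate
11 | racemic 4-[4-(benzyloxy)benzyl]-3-{2-[2-(benzyloxy)phenyl]ethyl}cyclobut-2-en-1-one | O=C1C=C(CCc2ccccc2OCc2ccccc2)C1Cc1ccc(OCc2ccccc2)cc1 | intermediate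
12 | chloroacetaldehyde dimethyl acetal (2-chloro-1,1-dimethoxyethane) | COC(CCl)OC | starting material
13 | 1-chloro-2-methoxyethene, E/Z mixture (formed in situ) | COC=CCl | intermediate
14 | sodium methoxyacetylide (formed in situ) | [Na+].[C-]#COC | intermediate
15 | methoxyacetylene | COC#C | intermediate
16 | (3E)-5-[4-(benzyloxy)phenyl]-3-{2-[2-(benzyloxy)phenyl]ethyl}penta-1,3-dien-1-one (formed in situ) | O=C=C/C(CCc1ccccc1OCc1ccccc1)=C/Cc1ccc(OCc2ccccc2)cc1 | intermediate
17 | racemic 4-{(2E)-1-[4-(benzyloxy)phenyl]-5-[2-(benzyloxy)phenyl]pent-2-en-3-yl}-3-methoxycyclobut-2-en-1-one (formed in situ) | COC1=CC(=O)C1/C(CCc1ccccc1OCc1ccccc1)=C/Cc1ccc(OCc2ccccc2)cc1 | intermediate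
18 | (3E,5E)-7-[4-(benzyloxy)phenyl]-5-{2-[2-(benzyloxy)phenyl]ethyl}-3-methoxyhepta-1,3,5-trien-1-one (formed in situ) | O=C=C/C(OC)=C\C(CCc1ccccc1OCc1ccccc1)=C\Cc1ccc(OCc2ccccc2)cc1 | intermediate
19 | racemic 6-[4-(benzyloxy)benzyl]-5-{2-[2-(benzyloxy)phenyl]ethyl}-3-methoxycyclohexa-2,4-dien-1-one (formed in situ) | COC1=CC(=O)C(Cc2ccc(OCc3ccccc3)cc2)C(CCc2ccccc2OCc2ccccc2)=C1 | intermediate
20 | 2-[4-(benzyloxy)benzyl]-3-{2-[2-(benzyloxy)phenyl]ethyl}-5-methoxyphenol | COc1cc(O)c(Cc2ccc(OCc3ccccc3)cc2)c(CCc2ccccc2OCc2ccccc2)c1 | intermediate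
21 | 2-(4-hydroxybenzyl)-3-[2-(2-hydroxyphenyl)ethyl]-5-methoxyphenol (achiral) | COc1cc(O)c(Cc2ccc(O)cc2)c(CCc2ccccc2O)c1 | target

Total step count: 6
Longest linear sequence: 4 steps (step 1 or step 2, then steps 3, 5 and 6)

Steps most likely to fail

Step 5. The terminal ynol ether may escape or polymerise at the temperature needed to open the cyclobutenone, so that the vinylketene is lost to dimerisation or to acylation of the product before it is intercepted. The fallback sets out from acetylide 14 and cyclobutenone 11 and returns at 20. After removal of ammonia, 14 is suspended in Et2O and silylated with Me3SiCl to give the distillable, much less volatile (methoxyethynyl)trimethylsilane F1. Heating F1 with 11 in toluene at 110 °C under ordinary reflux should give, with the same ketene–ynol ether orientation (silicon-bearing carbon to the ketene carbonyl), 2-[4-(benzyloxy)benzyl]-3-{2-[2-(benzyloxy)phenyl]ethyl}-5-methoxy-6-(trimethylsilyl)phenol F2. Ipso-protodesilylation of this electron-rich arylsilane with dilute TFA in CH2Cl2 at 0 °C then gives 20.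

Step 3. The monosubstituted keteniminium ion may be consumed by self-condensation or by attack on an arene faster than the unactivated alkyne adds to it. The fallback sets out from acid 1 and returns at cyclobutenone 11.
- Oxalyl chloride with cat. DMF converts 1 into 3-[4-(benzyloxy)phenyl]propanoyl chloride F3.
- Slow addition of Et3N to F3 and excess ethoxyacetylene (purchased as a hexane solution) in Et2O releases the aldoketene 3-[4-(benzyloxy)phenyl]prop-1-en-1-one F4 in the presence of its trap. Ketene–ynol ether [2+2] should then give 4-[4-(benzyloxy)benzyl]-3-ethoxycyclobut-2-en-1-one F5.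
- The C3 side chain comes from a Grignard reagent. Purchased 2-(2-hydroxyphenyl)ethanol is O-benzylated at the phenol (BnBr, K2CO3, acetone) to 2-[2-(benzyloxy)phenyl]ethanol F6, brominated (CBr4, PPh3) to 1-(benzyloxy)-2-(2-bromoethyl)benzene F7 and metalated (Mg, THF) to {2-[2-(benzyloxy)phenyl]ethyl}magnesium bromide F8.
- 1,2-Addition of F8 to F5 (CeCl3, THF, –78 °C) gives 4-[4-(benzyloxy)benzyl]-1-{2-[2-(benzyloxy)phenyl]ethyl}-3-ethoxycyclobut-2-en-1-ol F9.
- Dilute HCl in THF ionises the tertiary allylic alcohol and hydrolyses the enol ether (1,3-carbonyl transposition of a vinylogous ester). This places the carbonyl at the former C–OEt carbon and the phenethyl group at C3, which is 11.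

Step 2. The ambident propargyl/allenyl lithium may be alkylated at the allenic terminus, or halogen–metal exchange may lead to homocoupling of the benzylic bromide. The fallback sets out from bromide 4 and returns at alkyne 8. The lithium enolate of N-methoxy-N-methylacetamide (LDA, THF, –78 °C) is alkylated with 4 to give 3-[2-(benzyloxy)phenyl]-N-methoxy-N-methylpropanamide F10. DIBAL-H (THF, –78 °C) reduces it to 3-[2-(benzyloxy)phenyl]propanal F11. Ohira–Bestmann homologation (dimethyl (1-diazo-2-oxopropyl)phosphonate, K2CO3, MeOH, rt) then gives 8.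

Further compounds
F1 | step 5 | (methoxyethynyl)trimethylsilane | COC#C[Si](C)(C)C
F2 | step 5 | 2-[4-(benzyloxy)benzyl]-3-{2-[2-(benzyloxy)phenyl]ethyl}-5-methoxy-6-(trimethylsilyl)phenol | COc1cc(CCc2ccccc2OCc2ccccc2)c(Cc2ccc(OCc3ccccc3)cc2)c(O)c1[Si](C)(C)C
F3 | step 3 | 3-[4-(benzyloxy)phenyl]propanoyl chloride | O=C(Cl)CCc1ccc(OCc2ccccc2)cc1
F4 | step 3 | 3-[4-(benzyloxy)phenyl]prop-1-en-1-one | O=C=CCc1ccc(OCc2ccccc2)cc1
F5 | step 3 | racemic 4-[4-(benzyloxy)benzyl]-3-ethoxycyclobut-2-en-1-one | CCOC1=CC(=O)C1Cc1ccc(OCc2ccccc2)cc1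
F6 | step 3 | 2-[2-(benzyloxy)phenyl]ethanol | OCCc1ccccc1OCc1ccccc1
F7 | step 3 | 1-(benzyloxy)-2-(2-bromoethyl)benzene | BrCCc1ccccc1OCc1ccccc1
F8 | step 3 | {2-[2-(benzyloxy)phenyl]ethyl}magnesium bromide | Br[Mg]CCc1ccccc1OCc1ccccc1
F9 | step 3 | 4-[4-(benzyloxy)benzyl]-1-{2-[2-(benzyloxy)phenyl]ethyl}-3-ethoxycyclobut-2-en-1-ol, mixture of racemic diastereomers | CCOC1=CC(O)(CCc2ccccc2OCc2ccccc2)C1Cc1ccc(OCc2ccccc2)cc1
F10 | step 2 | 3-[2-(benzyloxy)phenyl]-N-methoxy-N-methylpropanamide | CON(C)C(=O)CCc1ccccc1OCc1ccccc1
F11 | step 2 | 3-[2-(benzyloxy)phenyl]propanal | O=CCCc1ccccc1OCc1ccccc1
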